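**Strategy**

- Retrosynthetic cuts (labdane numbering throughout): first the C15–O malonate ester bond, the C8–O bond (alkene hydration) and the C3–O bond (deoxygenation); then the ring bonds C4–C5 and C9–C10 together; last the chain bond C6–C7 between two C10 units.
- Enabling feature: rings A and B, with the tertiary carbinol at C8 and the equatorial CH2O group (C18) on C4, are the folded form of an all-E 13,14-dihydrogeranylgeranyl chain. Its C3=C4, C5=C10 and C8=C9 alkenes lie where C4–C5 and C9–C10 must form, and C8 is where the cation ends.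
- Forward order: (S)-citronellol (C7–C9, C11–C17) and geraniol (C1–C6, C10, C18–C20) are each oxidised at the E-methyl group and joined at C6–C7 by allyl sulfone alkylation and desulfonylation. The C3=C4 allylic alcohol is then epoxidised and one Lewis acid cascade closes ring A, then ring B.
- Stereochemistry: C13 is bought with (S)-citronellol. Sharpless epoxidation with D-(−)-diethyl tartrate sets C3 and C4, and anti opening plus chair-chair folding relay this to C4, C5, C9 and C10 of the ent-labdane. C8 comes from radical hydration on the face opposite the axial C10 methyl.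
- End game: the C3 oxygen is removed, C8 is hydrated, C15 is acylated with mono-benzyl malonate, and one hydrogenolysis frees the C18 alcohol and the acid.

Key step: step 13

Assumption: proton loss from the C8 cation in step 13 is drawn for the 8(17)-alkene; any 7-ene formed beside it has the same stereocentres, is taken unseparated through steps 14 and 15 and gives the same C8 radical in step 16, so it is not numbered separately.

**Route**

Step 1
Reactants: 1 (S)-citronellol
Product: 2 (S)-citronellyl tert-butyldiphenylsilyl ether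
Conditions: TBDPSCl, imidazole, DMF, 0 °C to rt
Reagents that add atoms: tert-butyl(chloro)diphenylsilane CC(C)(C)[Si](Cl)(c1ccccc1)c1ccccc1
Why: Imidazole-promoted silylation of a primary alcohol is dependable, does not touch the C13 stereocentre and gives a silyl ether robust enough for the acid, Lewis acid, base and radical steps that follow.

Step 2
Reactants: 2 (S)-citronellyl tert-butyldiphenylsilyl ether
Product: 4 (2E,6S)-8-(tert-butyldiphenylsilyloxy)-2,6-dimethyloct-2-en-1-ol, via enal 3 (not isolated)
Conditions: SeO2 (cat.), t-BuOOH, salicylic acid (cat.), CH2Cl2, rt; then NaBH4, MeOH, 0 °C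
Reagents that add atoms: tert-butyl hydroperoxide CC(C)(C)OO; selenium dioxide O=[Se]=O (catalytic oxygen carrier)
Why: In the Riley allylic oxidation (ene reaction with SeO2, then [2,3]-sigmatropic shift, t-BuOOH as terminal oxidant) a trisubstituted alkene is oxidised at the methyl group trans to the chain, so the E allylic alcohol should form, and NaBH4 returns over-oxidised enal 3 to the same alcohol.

Step 3
Reactants: 4 (2E,6S)-8-(tert-butyldiphenylsilyloxy)-2,6-dimethyloct-2-en-1-ol
Product: 5 (3S,6E)-8-bromo-3,7-dimethyloct-6-en-1-yl tert-butyldiphenylsilyl ether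
Conditions: CBr4, PPh3, CH2Cl2, 0 °C
Reagents that add atoms: carbon tetrabromide BrC(Br)(Br)Br
Why: The Appel reaction turns the primary allylic alcohol into the bromide by SN2 displacement of an oxyphosphonium ion under neutral conditions, which should keep the E geometry and the silyl ether.

Step 4
Reactants: 6 geraniol
Product: 7 geranyl bromide
Conditions: PBr3, Et2O, −10 to 0 °C
Reagents that add atoms: phosphorus tribromide BrP(Br)Br
Why: Bromination of a primary allylic alcohol with PBr3 at low temperature is a standard displacement that keeps the E alkene of the geranyl unit.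

Step 5
Reactants: 7 geranyl bromide
Product: 8 geranyl phenyl sulfone
Conditions: PhSO2Na, DMF, rt
Reagents that add atoms: sodium benzenesulfinate [Na+].[O-]S(=O)c1ccccc1
Why: The sulfinate anion is alkylated at sulfur by the primary allylic bromide (SN2), which gives the sulfone whose α-carbon (C6) will carry the carbanion.

Step 6
Reactants: 8 geranyl phenyl sulfone
Product: 10 (2E,6E)-2,6-dimethyl-8-(phenylsulfonyl)octa-2,6-dien-1-ol, via enal 9 (not isolated)
Conditions: SeO2 (cat.), t-BuOOH, salicylic acid (cat.), CH2Cl2, 0 °C to rt; then NaBH4, MeOH, 0 °C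
Reagents that add atoms: tert-butyl hydroperoxide CC(C)(C)OO; selenium dioxide O=[Se]=O (catalytic oxygen carrier)
Why: In this second Riley allylic oxidation the alkene next to the sulfonylmethyl group is deactivated towards the ene reaction, so SeO2 should take the distal alkene at its E-methyl group (the future C18), and NaBH4 reduces enal 9 to the alcohol.

Step 7
Reactants: 10 (2E,6E)-2,6-dimethyl-8-(phenylsulfonyl)octa-2,6-dien-1-ol
Product: 11 (2E,6E)-8-(tert-butyldimethylsilyloxy)geranyl phenyl sulfone
Conditions: TBSCl, imidazole, CH2Cl2, 0 °C to rt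
Reagents that add atoms: tert-butyl(chloro)dimethylsilane CC(C)(C)[Si](C)(C)Cl
Why: Silylation of the primary allylic alcohol gives a TBS ether that tolerates the sulfonyl carbanion and can later be removed by mild acid beside the TBDPS ether.

Step 8
Reactants: 11 (2E,6E)-8-(tert-butyldimethylsilyloxy)geranyl phenyl sulfone; 5 (3S,6E)-8-bromo-3,7-dimethyloct-6-en-1-yl tert-butyldiphenylsilyl ether
Product: 13 coupled C20 allylic sulfone (both epimers at the sulfonyl carbon C6), via lithiated sulfone 12 (not isolated)
Conditions: n-BuLi, THF, −78 °C; then 5, −78 to −20 °C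
Reagents that add atoms: none
Why: Alkylation of the lithiated allyl sulfone 12 by the primary allylic bromide (sulfone-based allyl-allyl coupling) occurs at the carbon α to sulfur and by direct SN2 attack, forming C6–C7 with all alkene geometries kept; the sulfonyl-bearing carbon arises as both epimers and is erased in step 9.

Step 9
Reactants: 13 coupled C20 allylic sulfone
Product: 14 (2E,6E,10E,14S)-1-(tert-butyldimethylsilyloxy)-16-(tert-butyldiphenylsilyloxy)-2,6,10,14-tetramethylhexadeca-2,6,10-triene
Conditions: PdCl2(dppp) (cat.), LiBHEt3, THF, 0 °C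
Reagents that add atoms: none
Why: In this palladium-catalysed reductive desulfonylation, zerovalent palladium formed in situ ionises the allylic sulfone to a π-allyl complex and hydride from LiBHEt3 is delivered to the less substituted terminus C6, which should keep the E trisubstituted C5=C10 alkene in place.

Step 10
Reactants: 14 bis-silyl ether of the all-E C20 triene
Product: 15 (2E,6E,10E,14S)-16-(tert-butyldiphenylsilyloxy)-2,6,10,14-tetramethylhexadeca-2,6,10-trien-1-ol
Conditions: camphorsulfonic acid (cat.), MeOH/CH2Cl2, 0 °C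
Reagents that add atoms: none
Why: Acid-catalysed methanolysis removes the unhindered primary allylic TBS ether much faster than the bulky TBDPS ether, freeing only the C18 alcohol.

Step 11
Reactants: 15 all-E C20 trienol
Product: 16 (2R,3R)-2,3-epoxy alcohol of 15
Conditions: Ti(OiPr)4 (cat.), D-(−)-diethyl tartrate (cat.), t-BuOOH, 4 Å molecular sieves, CH2Cl2, −20 °C
Reagents that add atoms: tert-butyl hydroperoxide CC(C)(C)OO
Why: In the Sharpless asymmetric epoxidation titanium tartrate binds the allylic alcohol, so only the C3=C4 alkene reacts, and D-(−)-diethyl tartrate delivers oxygen to the face that gives the (2R,3R)-epoxide (C3 and C4 of the future ring A) under catalyst control, the remote C13 centre having no say.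

Step 12
Reactants: 16 (2R,3R)-epoxy alcohol
Product: 18 (2R,3R)-epoxy benzyl ether, via sodium alkoxide 17 (not isolated)
Conditions: NaH, THF, 0 °C; then BnBr, Bu4NI (cat.), 0 °C
Reagents that add atoms: benzyl bromide BrCc1ccccc1
Why: Williamson etherification of sodium alkoxide 17 with benzyl bromide in an aprotic solvent at 0 °C should outrun Payne rearrangement of the epoxy alkoxide and gives an ether that is inert to the Lewis acid and is removed at the very end.

Step 13
Reactants: 18 (2R,3R)-epoxy benzyl ether
Product: 19 (3R,4S,5S,9R,10S,13S)-18-benzyloxy-15-(tert-butyldiphenylsilyloxy)labd-8(17)-en-3-ol (ent-labdane bicycle)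
Conditions: MeAlCl2, CH2Cl2, −78 °C; then Et3N, aq. potassium sodium tartrate
Reagents that add atoms: none
Why: MeAlCl2 binds the epoxide oxygen, the C5=C10 alkene attacks the tertiary C4 from the side opposite the breaking C4–O bond, the C8=C9 alkene takes the C10 cation that develops, and the tertiary C8 cation ends the cascade by losing a C17 proton, which the Al–CH3 bond removes as methane. The closest known reaction type is the Lewis acid-promoted cationic epoxy-polyene cyclization of ethers of Sharpless-derived 2,3-epoxy alcohols. Ring A closes by 6-endo attack of C5 on C4 (C4–C5 bond) and ring B by 6-endo attack of C9 on C10 (C9–C10 bond), both through chair arrangements of the all-E chain. C4 is set by inversion at the epoxide carbon, which places the E-derived CH2OBn group equatorial and the methyl axial while the retained C3–O bond becomes equatorial; C5 and C10 are set by anti addition across the E C5=C10 alkene (trans ring fusion, axial C20) and C9 by the E C8=C9 alkene in the second chair (H-9 anti to C20), and the (2R,3R) epoxide decides which face of C5=C10 reaches C4, hence the ent series. The step needs face selectivity in the first closure, chair-chair folding and a kinetic proton loss that avoids C9; the defined epoxide, three E trisubstituted alkenes that make every cation tertiary, the absence of nucleophiles other than two weakly basic ethers, and a proton-scavenging Lewis acid at −78 °C should secure them.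

Step 14
Reactants: 19 ent-labdane bicycle with free C3 alcohol
Product: 22 O-(C3) S-methyl dithiocarbonate (xanthate) of 19, via sodium alkoxide 20 (not isolated), via sodium xanthate 21 (not isolated)
Conditions: NaH, imidazole (cat.), THF, 0 °C to rt; CS2; then MeI
Reagents that add atoms: carbon disulfide S=C=S; iodomethane CI
Why: In this xanthate formation the alkoxide of the equatorial, neopentyl-type C3 alcohol adds to CS2 and the dithiocarbonate salt 21 is methylated at sulfur, a sequence that works on hindered secondary alcohols where acylation is slow.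

Step 15
Reactants: 22 C3 xanthate
Product: 23 (4S,5S,9R,10S,13S)-18-benzyloxy-15-(tert-butyldiphenylsilyloxy)labd-8(17)-ene
Conditions: Bu3SnH, AIBN (cat.), toluene, 110 °C
Reagents that add atoms: none
Why: In the Barton-McCombie deoxygenation the stannyl radical adds to the thiocarbonyl sulfur, β-scission gives the secondary C3 radical, which takes hydrogen from Bu3SnH, and the isolated alkene, the ethers and all stereocentres are outside the radical chain.

Step 16
Reactants: 23 3-deoxy 8(17)-alkene
Product: 25 (4S,5S,8S,9S,10R,13S)-18-benzyloxy-15-(tert-butyldiphenylsilyloxy)labdan-8-ol, via hydroperoxide 24 (not isolated)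
Conditions: Mn(dpm)3 (cat.; dpm = 2,2,6,6-tetramethylheptane-3,5-dionate), PhSiH3, O2 (1 atm), i-PrOH/CH2Cl2, 0 °C to rt; then PPh3
Reagents that add atoms: dioxygen O=O
Why: In the Mukaiyama hydration by metal-hydride hydrogen atom transfer the manganese hydride gives hydrogen to C17 (or to C7 of the 7-ene isomer), the tertiary C8 radical is trapped by O2 on the face opposite the axial C10 methyl and PPh3 reduces hydroperoxide 24, so the C8 hydroxyl should be equatorial and the C17 methyl axial (8S).

Step 17
Reactants: 25 8-hydroxy ent-labdane with C15 silyl ether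
Product: 26 (4S,5S,8S,9S,10R,13S)-18-benzyloxylabdane-8,15-diol
Conditions: Bu4NF, THF, rt
Reagents that add atoms: none
Why: Fluoride cleaves the Si–O bond of the silyl ether (desilylation) and leaves the benzyl ether and the tertiary alcohol unchanged.

Step 18
Reactants: 26 18-benzyloxylabdane-8,15-diol; 27 mono-benzyl malonate
Product: 28 benzyl (4S,5S,8S,9S,10R,13S)-18-benzyloxy-8-hydroxylabdan-15-yl malonate
Conditions: DCC, DMAP (cat.), CH2Cl2, 0 °C to rt
Reagents that add atoms: none
Why: Steglich esterification (carbodiimide activation, DMAP catalysis) acylates the primary C15 alcohol, while the hindered tertiary C8 alcohol does not react.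

Step 19
Reactants: 28 benzyl malonate diester with C18 benzyl ether
Product: 29 (4S,5S,8S,9S,10R,13S)-8,18-dihydroxylabdan-15-yl hydrogen malonate (CNP0324566.1)
Conditions: H2 (1 atm), 10% Pd/C, EtOAc, rt
Reagents that add atoms: none
Why: Catalytic hydrogenolysis cleaves both benzylic C–O bonds, of the benzyl ester and of the benzyl ether, under neutral conditions in which the tertiary alcohol and the malonic half ester persist.

**Compound list**

1 | (S)-citronellol, (3S)-3,7-dimethyloct-6-en-1-ol | C[C@H](CCO)CCC=C(C)C | starting material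
2 | (S)-citronellyl tert-butyldiphenylsilyl ether | C[C@H](CCO[Si](c1ccccc1)(c1ccccc1)C(C)(C)C)CCC=C(C)C | intermediate
3 | (2E,6S)-8-(tert-butyldiphenylsilyloxy)-2,6-dimethyloct-2-enal (not isolated) | C[C@H](CCO[Si](c1ccccc1)(c1ccccc1)C(C)(C)C)CC/C=C(\C)C=O | intermediate
4 | (2E,6S)-8-(tert-butyldiphenylsilyloxy)-2,6-dimethyloct-2-en-1-ol | C[C@H](CCO[Si](c1ccccc1)(c1ccccc1)C(C)(C)C)CC/C=C(\C)CO | intermediate
5 | (3S,6E)-8-bromo-3,7-dimethyloct-6-en-1-yl tert-butyldiphenylsilyl ether (bromide on C7) | C[C@H](CCO[Si](c1ccccc1)(c1ccccc1)C(C)(C)C)CC/C=C(\C)CBr | intermediate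
6 | geraniol, (2E)-3,7-dimethylocta-2,6-dien-1-ol | CC(C)=CCC/C(C)=C/CO | starting material
7 | geranyl bromide | CC(C)=CCC/C(C)=C/CBr | intermediate
8 | geranyl phenyl sulfone | CC(C)=CCC/C(C)=C/CS(=O)(=O)c1ccccc1 | intermediate
9 | (2E,6E)-2,6-dimethyl-8-(phenylsulfonyl)octa-2,6-dienal (not isolated) | O=C/C(C)=C/CC/C(C)=C/CS(=O)(=O)c1ccccc1 | intermediate
10 | (2E,6E)-2,6-dimethyl-8-(phenylsulfonyl)octa-2,6-dien-1-ol | OC/C(C)=C/CC/C(C)=C/CS(=O)(=O)c1ccccc1 | intermediate
11 | (2E,6E)-8-(tert-butyldimethylsilyloxy)geranyl phenyl sulfone | CC(C)(C)[Si](C)(C)OC/C(C)=C/CC/C(C)=C/CS(=O)(=O)c1ccccc1 | intermediate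
12 | α-lithio derivative of 11, carbanion at the sulfonyl-bearing carbon C6 (not isolated) | [Li+].CC(C)(C)[Si](C)(C)OC/C(C)=C/CC/C(C)=C/[CH-]S(=O)(=O)c1ccccc1 | intermediate
13 | (2E,6E,10E,14S)-1-(tert-butyldimethylsilyloxy)-16-(tert-butyldiphenylsilyloxy)-2,6,10,14-tetramethyl-8-(phenylsulfonyl)hexadeca-2,6,10-triene, both C8 epimers | C[C@H](CCO[Si](c1ccccc1)(c1ccccc1)C(C)(C)C)CC/C=C(\C)CC(S(=O)(=O)c1ccccc1)/C=C(C)/CC/C=C(C)/CO[Si](C)(C)C(C)(C)C | intermediate
14 | (2E,6E,10E,14S)-1-(tert-butyldimethylsilyloxy)-16-(tert-butyldiphenylsilyloxy)-2,6,10,14-tetramethylhexadeca-2,6,10-triene | C[C@H](CCO[Si](c1ccccc1)(c1ccccc1)C(C)(C)C)CC/C=C(\C)CC/C=C(C)/CC/C=C(C)/CO[Si](C)(C)C(C)(C)C | intermediate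
15 | (2E,6E,10E,14S)-16-(tert-butyldiphenylsilyloxy)-2,6,10,14-tetramethylhexadeca-2,6,10-trien-1-ol | C[C@H](CCO[Si](c1ccccc1)(c1ccccc1)C(C)(C)C)CC/C=C(\C)CC/C=C(C)/CC/C=C(C)/CO | intermediate
16 | [(2R,3R)-3-{(3E,7E,11S)-13-(tert-butyldiphenylsilyloxy)-3,7,11-trimethyltrideca-3,7-dien-1-yl}-2-methyloxiran-2-yl]methanol | C[C@H](CCO[Si](c1ccccc1)(c1ccccc1)C(C)(C)C)CC/C=C(\C)CC/C=C(\C)CC[C@H]1O[C@]1(C)CO | intermediate
17 | sodium alkoxide of 16 (not isolated) | [Na+].C[C@H](CCO[Si](c1ccccc1)(c1ccccc1)C(C)(C)C)CC/C=C(\C)CC/C=C(\C)CC[C@H]1O[C@]1(C)C[O-] | intermediate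
18 | (2R,3R)-2-(benzyloxymethyl)-2-methyl-3-{(3E,7E,11S)-13-(tert-butyldiphenylsilyloxy)-3,7,11-trimethyltrideca-3,7-dien-1-yl}oxirane | C[C@H](CCO[Si](c1ccccc1)(c1ccccc1)C(C)(C)C)CC/C=C(\C)CC/C=C(\C)CC[C@H]1O[C@]1(C)COCc1ccccc1 | intermediate
19 | (3R,4S,5S,9R,10S,13S)-18-benzyloxy-15-(tert-butyldiphenylsilyloxy)labd-8(17)-en-3-ol (ent-labdane; 3-OH and 4-CH2OBn equatorial, 4-CH3 and C20 axial and cis, H-5 and H-9 trans to C20) | C[C@H](CCO[Si](c1ccccc1)(c1ccccc1)C(C)(C)C)CC[C@H]1[C@]2(C)CC[C@@H](O)[C@](C)(COCc3ccccc3)[C@H]2CCC1=C | intermediate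
20 | sodium C3 alkoxide of 19 (not isolated) | [Na+].C[C@H](CCO[Si](c1ccccc1)(c1ccccc1)C(C)(C)C)CC[C@H]1[C@]2(C)CC[C@@H]([O-])[C@](C)(COCc3ccccc3)[C@H]2CCC1=C | intermediate
21 | sodium O-(C3) dithiocarbonate of 19 (not isolated) | [Na+].C[C@H](CCO[Si](c1ccccc1)(c1ccccc1)C(C)(C)C)CC[C@H]1[C@]2(C)CC[C@@H](OC(=S)[S-])[C@](C)(COCc3ccccc3)[C@H]2CCC1=C | intermediate
22 | O-[(3R,4S,5S,9R,10S,13S)-18-benzyloxy-15-(tert-butyldiphenylsilyloxy)labd-8(17)-en-3-yl] S-methyl dithiocarbonate | C[C@H](CCO[Si](c1ccccc1)(c1ccccc1)C(C)(C)C)CC[C@H]1[C@]2(C)CC[C@@H](OC(=S)SC)[C@](C)(COCc3ccccc3)[C@H]2CCC1=C | intermediate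
23 | (4S,5S,9R,10S,13S)-18-benzyloxy-15-(tert-butyldiphenylsilyloxy)labd-8(17)-ene | C[C@H](CCO[Si](c1ccccc1)(c1ccccc1)C(C)(C)C)CC[C@H]1[C@]2(C)CCC[C@](C)(COCc3ccccc3)[C@H]2CCC1=C | intermediate
24 | (4S,5S,8S,9S,10R,13S)-18-benzyloxy-15-(tert-butyldiphenylsilyloxy)labdan-8-yl hydroperoxide (not isolated) | C[C@H](CCO[Si](c1ccccc1)(c1ccccc1)C(C)(C)C)CC[C@H]1[C@]2(C)CCC[C@](C)(COCc3ccccc3)[C@H]2CC[C@]1(C)OO | intermediate
25 | (4S,5S,8S,9S,10R,13S)-18-benzyloxy-15-(tert-butyldiphenylsilyloxy)labdan-8-ol (8-OH equatorial, C17 axial) | C[C@H](CCO[Si](c1ccccc1)(c1ccccc1)C(C)(C)C)CC[C@H]1[C@]2(C)CCC[C@](C)(COCc3ccccc3)[C@H]2CC[C@]1(C)O | intermediate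
26 | (4S,5S,8S,9S,10R,13S)-18-benzyloxylabdane-8,15-diol | C[C@H](CCO)CC[C@H]1[C@]2(C)CCC[C@](C)(COCc3ccccc3)[C@H]2CC[C@]1(C)O | intermediate
27 | mono-benzyl malonate, 3-(benzyloxy)-3-oxopropanoic acid | O=C(O)CC(=O)OCc1ccccc1 | starting material
28 | benzyl (4S,5S,8S,9S,10R,13S)-18-benzyloxy-8-hydroxylabdan-15-yl malonate | C[C@H](CCOC(=O)CC(=O)OCc1ccccc1)CC[C@H]1[C@]2(C)CCC[C@](C)(COCc3ccccc3)[C@H]2CC[C@]1(C)O | intermediate
29 | (4S,5S,8S,9S,10R,13S)-8,18-dihydroxylabdan-15-yl hydrogen malonate, CNP0324566.1 | C[C@H](CCOC(=O)CC(=O)O)CC[C@H]1[C@]2(C)CCC[C@](C)(CO)[C@H]2CC[C@]1(C)O | target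

**Count**

Total step count: 19.
Longest linear sequence: 16 steps (geraniol 6 to target 29, steps 4 to 19). The citronellol branch (steps 1 to 3) joins at step 8.

**Steps most likely to fail**

Step 13 (bicyclization). The electron-withdrawing benzyloxymethyl group may slow ionisation of the epoxide. The cascade could then stop after ring A, the C10 cation could be captured by the epoxide oxygen, or the epoxide could rearrange by hydride shift; proton loss may also drift towards C9. The fallback makes the same two ring bonds through a radical instead of a cation. Starting from 18, Cp2TiCl (trivalent titanium, made in the flask from Cp2TiCl2 and Mn dust in THF at rt) opens the epoxide by single electron transfer to the tertiary C4 radical. This radical closes ring A (C4–C5) and ring B (C9–C10) by two 6-endo additions and ends by loss of a C17 hydrogen to the 8(17)-alkene. Aqueous work-up of the titanium alkoxide returns to 19 without any new isolated compound (F0). In this variant C4 rests on the chair preference of the radical (benzyloxymethyl equatorial) instead of on inversion, while C5, C9 and C10 again follow from chair-chair folding with the C3 oxygen equatorial.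

Step 16 (hydration). Capture of the planar C8 radical by O2 may show poor facial selectivity, or hydrogen atom transfer to the trisubstituted 7-ene portion may be slow, so that the material does not converge. The fallback is an ionic two-step sequence that sets out from 23. mCPBA (NaHCO3, CH2Cl2, 0 °C) should epoxidise the exocyclic alkene from the face opposite the axial C10 methyl to give 18-benzyloxy-15-(tert-butyldiphenylsilyloxy)-8,17-epoxy-ent-labdane F1. LiAlH4 (THF, 0 °C to rt) then delivers hydride to the primary C17 and gives tertiary alcohol 25, with the oxygen where the peracid placed it. This serves only the 8(17)-alkene part of the material.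

Step 6 (allylic oxidation of the sulfone). Incomplete conversion, over-oxidation and competing oxidation at other allylic positions may erode throughput at the start of the longest sequence. The fallback rebuilds the oxidised terminus by olefination instead of C–H oxidation and sets out from 8. mCPBA (CH2Cl2, 0 °C) epoxidises the more electron-rich distal alkene to 6,7-epoxygeranyl phenyl sulfone F2. H5IO6 (THF/H2O, 0 °C) cleaves the epoxide, with loss of acetone, to (4E)-4-methyl-6-(phenylsulfonyl)hex-4-enal F3. The stabilised ylide Ph3P=C(CH3)CO2Et (CH2Cl2, rt) gives, by E-selective Wittig reaction, ethyl (2E,6E)-2,6-dimethyl-8-(phenylsulfonyl)octa-2,6-dienoate F4. i-Bu2AlH (CH2Cl2, −78 °C) reduces the ester to allylic alcohol 10, where the route is rejoined.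

Further compounds
F0 | step 13 | none | none
F1 | step 16 | 18-benzyloxy-15-(tert-butyldiphenylsilyloxy)-8,17-epoxy-ent-labdane, (13S), epoxide oxygen on the ring face opposite the C10 methyl | C[C@H](CCO[Si](c1ccccc1)(c1ccccc1)C(C)(C)C)CC[C@H]1[C@]2(C)CCC[C@](C)(COCc3ccccc3)[C@H]2CC[C@@]14CO4
F2 | step 6 | 6,7-epoxygeranyl phenyl sulfone, 2,2-dimethyl-3-[(3E)-3-methyl-5-(phenylsulfonyl)pent-3-en-1-yl]oxirane (racemic at the epoxide) | CC1(C)OC1CC/C(C)=C/CS(=O)(=O)c1ccccc1
F3 | step 6 | (4E)-4-methyl-6-(phenylsulfonyl)hex-4-enal | O=CCC/C(C)=C/CS(=O)(=O)c1ccccc1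
F4 | step 6 | ethyl (2E,6E)-2,6-dimethyl-8-(phenylsulfonyl)octa-2,6-dienoate | CCOC(=O)/C(C)=C/CC/C(C)=C/CS(=O)(=O)c1ccccc1
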